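**Plan**
- Retrosynthesis: the two O–Si bonds are cut first, then the C3–C4 bond of ring C, then the O1–C2 (aryl–O–vinyl) bond, then the formyl C–C bond at C4a and the prenyl C–C bond at C8 of ring A.
- Enabling feature: C4 is an aryl ketone carbon ortho to O1 on ring A, and C3 is a CH2 next to the O- and aryl-bearing C2. Ring C is therefore the formal adduct of a ring-A formyl C–H across a 1-arylvinyl aryl ether (O1–C2(=C3H2)–ring B), an isomer of the silylated target.
- Ring A: phloroglucinol keeps one free phenol (the future O1), which directs both the prenyl group (O-tert-prenylation, Claisen shift to C8) and the formyl group (magnesium-mediated ortho-formylation at C4a).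
- Ring B: 4-hydroxybenzaldehyde is O-prenylated, homologated to the alkyne and converted into the 1-arylvinyl boronate, which is joined to O1 by copper-mediated C–O coupling.
- Ring C is closed last by rhodium-catalysed enantioselective intramolecular hydroacylation. C2 (S), the only stereocentre, is set there by the chiral bisphosphine; buffered desilylation gives the target.

Key step: step 9

Remark: tert-butyl (2-methylbut-3-en-2-yl) carbonate is taken as a purchasable reagent, and the enantiomer of the ligand that delivers the drawn configuration in the key step is fixed in a model run.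

**Route**

Step 1
Reactants: 1 phloroglucinol (benzene-1,3,5-triol); 2 triisopropylsilyl chloride
Product: 4 3,5-bis(triisopropylsilyloxy)phenol, via monosilyl ether 3 (not isolated)
Conditions: i-Pr3SiCl (2.0 equiv), imidazole (4 equiv), DMF, 0 °C to rt; chromatography
Reagents that add atoms: triisopropylsilyl chloride, CC(C)[Si](Cl)(C(C)C)C(C)C
Why: Imidazole-promoted silylation of phenols is general, and because the three hydroxyl groups of 1 are equivalent the bis-silyl ether forms by statistical silylation through the monosilyl ether and is separated from under- and over-silylated material, leaving exactly one free phenol, the future O1.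

Step 2
Reactants: 4 3,5-bis(triisopropylsilyloxy)phenol; 5 tert-butyl (2-methylbut-3-en-2-yl) carbonate
Product: 6 1-(2-methylbut-3-en-2-yloxy)-3,5-bis(triisopropylsilyloxy)benzene
Conditions: Pd(PPh3)4 (2 mol%), 4 Å MS, THF, 0 °C
Reagents that add atoms: tert-butyl (2-methylbut-3-en-2-yl) carbonate, C=CC(C)(C)OC(=O)OC(C)(C)C
Why: Decarboxylative Tsuji–Trost O-allylation: zerovalent palladium ionises the tertiary carbonate to a 1,1-dimethyl-π-allyl complex and tert-butoxide, which deprotonates 4, and the phenoxide attacks the more substituted allyl terminus under kinetic control at low temperature to give the tert-prenyl ether.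

Step 3
Reactants: 6 1-(2-methylbut-3-en-2-yloxy)-3,5-bis(triisopropylsilyloxy)benzene
Product: 8 2-(3-methylbut-2-enyl)-3,5-bis(triisopropylsilyloxy)phenol, via ortho-dienone 7 (not isolated)
Conditions: N,N-diethylaniline, 130 °C
Reagents that add atoms: none
Why: Aromatic Claisen rearrangement: the [3,3] shift through a chair transition state delivers the unsubstituted allyl terminus to one of the two equivalent ortho carbons and the dienone tautomerises to the phenol, which places the prenyl group on the carbon next to the future O1 (C8 of the target) without any regiochemical choice.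

Step 4
Reactants: 8 2-(3-methylbut-2-enyl)-3,5-bis(triisopropylsilyloxy)phenol; 9 paraformaldehyde
Product: 11 2-hydroxy-3-(3-methylbut-2-enyl)-4,6-bis(triisopropylsilyloxy)benzaldehyde, via salicyl alcohol 10 (not isolated)
Conditions: MgCl2 (2 equiv), Et3N (4 equiv), (CH2O)n (excess), MeCN, 80 °C
Reagents that add atoms: paraformaldehyde (as formaldehyde), C=O
Why: Magnesium-mediated ortho-formylation (Casnati–Skattebøl): the magnesium phenoxide delivers formaldehyde only to a carbon ortho to the free hydroxyl, of which a single one is left, and a second formaldehyde oxidises the hydroxymethyl intermediate by hydride transfer, while the base-buffered, aprotic medium leaves the prenyl alkene and the silyl ethers alone.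

Step 5
Reactants: 12 4-hydroxybenzaldehyde; 13 1-bromo-3-methylbut-2-ene (prenyl bromide)
Product: 14 4-(3-methylbut-2-enyloxy)benzaldehyde
Conditions: K2CO3, DMF, rt
Reagents that add atoms: 1-bromo-3-methylbut-2-ene, CC(C)=CCBr
Why: Williamson ether synthesis of a phenoxide with a primary allylic bromide under mild carbonate conditions, O-alkylation being favoured in a polar aprotic solvent.

Step 6
Reactants: 14 4-(3-methylbut-2-enyloxy)benzaldehyde; 15 dimethyl (1-diazo-2-oxopropyl)phosphonate
Product: 17 1-ethynyl-4-(3-methylbut-2-enyloxy)benzene, via diazoalkene 16 (not isolated)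
Conditions: K2CO3, MeOH, rt
Reagents that add atoms: dimethyl (1-diazo-2-oxopropyl)phosphonate, COP(=O)(OC)C(=[N+]=[N-])C(C)=O
Why: Ohira–Bestmann (Seyferth–Gilbert) homologation: methanolysis of 15 releases the diazomethylphosphonate anion, whose Horner–Wadsworth–Emmons reaction with the aldehyde gives the diazoalkene that loses nitrogen and undergoes a 1,2-hydrogen shift to the terminal alkyne under conditions that do not touch the allyl aryl ether.

Step 7
Reactants: 17 1-ethynyl-4-(3-methylbut-2-enyloxy)benzene; 18 2-methoxy-4,4,5,5-tetramethyl-1,3,2-dioxaborolane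
Product: 20 4,4,5,5-tetramethyl-2-{1-[4-(3-methylbut-2-enyloxy)phenyl]ethenyl}-1,3,2-dioxaborolane, via vinylalane 19 (not isolated)
Conditions: NiCl2(dppp) (3 mol%), i-Bu2AlH (1.3 equiv), THF, 0 °C to rt; then 18 (3 equiv), 0 to 80 °C
Reagents that add atoms: 2-methoxy-4,4,5,5-tetramethyl-1,3,2-dioxaborolane, COB1OC(C)(C)C(C)(C)O1
Why: Nickel-catalysed Markovnikov (α-selective) hydroalumination of a terminal aryl alkyne places aluminium on the aryl-bearing carbon, and aluminium-to-boron exchange with the methoxyboronate gives the 1-arylvinyl boronate, the trisubstituted prenyl alkene being too hindered to be hydroaluminated.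

Step 8
Reactants: 11 2-hydroxy-3-(3-methylbut-2-enyl)-4,6-bis(triisopropylsilyloxy)benzaldehyde; 20 4,4,5,5-tetramethyl-2-{1-[4-(3-methylbut-2-enyloxy)phenyl]ethenyl}-1,3,2-dioxaborolane
Product: 21 3-(3-methylbut-2-enyl)-2-{1-[4-(3-methylbut-2-enyloxy)phenyl]ethenyloxy}-4,6-bis(triisopropylsilyloxy)benzaldehyde
Conditions: 20 (2.5 equiv), Cu(OAc)2 (2 equiv), Et3N (4 equiv), 4 Å MS, CH2Cl2, dry air, rt; chromatography on Et3N-deactivated silica
Reagents that add atoms: none
Why: Chan–Lam oxidative C–O coupling: the phenoxide and the alkenyl group meet on copper and C–O reductive elimination gives the aryl alkenyl ether at room temperature under weakly basic conditions that spare the aldehyde, the silyl ethers and the acid-labile enol ether, this coupling type being known to accept di-ortho-substituted phenols and alkenyl pinacol boronates.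

Step 9
Reactants: 21 3-(3-methylbut-2-enyl)-2-{1-[4-(3-methylbut-2-enyloxy)phenyl]ethenyloxy}-4,6-bis(triisopropylsilyloxy)benzaldehyde
Product: 22 (2S)-8-(3-methylbut-2-enyl)-2-[4-(3-methylbut-2-enyloxy)phenyl]-5,7-bis(triisopropylsilyloxy)-2,3-dihydro-4H-chromen-4-one
Conditions: [Rh(cod)Cl]2 (2.5 mol%), DTBM-SEGPHOS (5.5 mol%) of the enantiomeric series that gives 22, NaB[3,5-(CF3)2C6H3]4 (5 mol%), THF, 60 °C, acid-free glassware
Reagents that add atoms: none
Why: Proposed new method: the cationic rhodium bisphosphine catalyst (monovalent rhodium) should add oxidatively into the formyl C–H bond of 21, the acyl rhodium hydride (trivalent rhodium) then binds the tethered 1,1-disubstituted enol ether, hydride migrates to the oxygen- and aryl-bearing carbon (future C2) while rhodium takes the terminal CH2, and C–C reductive elimination from the seven-membered acyl alkyl rhodacycle forms C3–C4 and returns the catalyst. The closest known reaction type is the rhodium/DTBM-SEGPHOS-catalysed endo- and enantioselective hydroacylation of ortho-allylbenzaldehydes and N-allylindole-2-carbaldehydes that carry 1,1-disubstituted alkenes, which gives six-membered ketones with a β-stereocentre; here the CH2 or N link of those tethers is replaced by an ether oxygen bound directly to the alkene, a substrate class on which the reaction has not been shown. Ring C closes in the 6-endo-trig mode (both alkene carbons end up in the ring). C2 is set under catalyst control in the hydride insertion, the C2-symmetric ligand shielding one enantiotopic alkene face so that hydrogen arrives on the Re face of C2 to give (S). Endo over exo regiochemistry is secured by the 1,1-disubstitution (the exo path needs a tertiary alkyl rhodium) and by the polarity of the enol ether, whose nucleophilic CH2 terminus binds the cationic metal as in cationic Heck arylations of vinyl ethers; hydroacylation should outrun decarbonylation because the alkene is held next to the acyl group, alkene isomerisation is impossible for lack of an allylic hydrogen, and the trisubstituted prenyl alkenes are out of reach of the acyl rhodium and poor insertion partners.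

Step 10
Reactants: 22 (2S)-8-(3-methylbut-2-enyl)-2-[4-(3-methylbut-2-enyloxy)phenyl]-5,7-bis(triisopropylsilyloxy)-2,3-dihydro-4H-chromen-4-one
Product: 23 (2S)-5,7-dihydroxy-8-(3-methylbut-2-enyl)-2-[4-(3-methylbut-2-enyloxy)phenyl]-2,3-dihydro-4H-chromen-4-one (target)
Conditions: n-Bu4NF (2.5 equiv), AcOH (2.5 equiv), THF, 0 °C
Reagents that add atoms: none
Why: Fluoride cleaves the two aryl silyl ethers, which are activated by the ortho/para carbonyl group, and the acetic acid buffer keeps the liberated phenols protonated so that the flavanone cannot open by retro-oxa-Michael elimination and C2 keeps its configuration, while the allyl aryl ether and the prenyl alkene are inert to fluoride.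

**Compound list**

1 | phloroglucinol (benzene-1,3,5-triol) | Oc1cc(O)cc(O)c1 | starting material
2 | triisopropylsilyl chloride | CC(C)[Si](Cl)(C(C)C)C(C)C | starting material
3 | 5-(triisopropylsilyloxy)benzene-1,3-diol | Oc1cc(O)cc(O[Si](C(C)C)(C(C)C)C(C)C)c1 | intermediate
4 | 3,5-bis(triisopropylsilyloxy)phenol | Oc1cc(O[Si](C(C)C)(C(C)C)C(C)C)cc(O[Si](C(C)C)(C(C)C)C(C)C)c1 | intermediate
5 | tert-butyl (2-methylbut-3-en-2-yl) carbonate | C=CC(C)(C)OC(=O)OC(C)(C)C | starting material
6 | 1-(2-methylbut-3-en-2-yloxy)-3,5-bis(triisopropylsilyloxy)benzene | C=CC(C)(C)Oc1cc(O[Si](C(C)C)(C(C)C)C(C)C)cc(O[Si](C(C)C)(C(C)C)C(C)C)c1 | intermediate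
7 | 6-(3-methylbut-2-enyl)-3,5-bis(triisopropylsilyloxy)cyclohexa-2,4-dien-1-one | CC(C)=CCC1C(=O)C=C(O[Si](C(C)C)(C(C)C)C(C)C)C=C1O[Si](C(C)C)(C(C)C)C(C)C | intermediate
8 | 2-(3-methylbut-2-enyl)-3,5-bis(triisopropylsilyloxy)phenol | CC(C)=CCc1c(O)cc(O[Si](C(C)C)(C(C)C)C(C)C)cc1O[Si](C(C)C)(C(C)C)C(C)C | intermediate
9 | paraformaldehyde (formaldehyde unit) | C=O | starting material
10 | 2-(hydroxymethyl)-6-(3-methylbut-2-enyl)-3,5-bis(triisopropylsilyloxy)phenol | OCc1c(O)c(CC=C(C)C)c(O[Si](C(C)C)(C(C)C)C(C)C)cc1O[Si](C(C)C)(C(C)C)C(C)C | intermediate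
11 | 2-hydroxy-3-(3-methylbut-2-enyl)-4,6-bis(triisopropylsilyloxy)benzaldehyde | O=Cc1c(O)c(CC=C(C)C)c(O[Si](C(C)C)(C(C)C)C(C)C)cc1O[Si](C(C)C)(C(C)C)C(C)C | intermediate
12 | 4-hydroxybenzaldehyde | O=Cc1ccc(O)cc1 | starting material
13 | 1-bromo-3-methylbut-2-ene (prenyl bromide) | CC(C)=CCBr | starting material
14 | 4-(3-methylbut-2-enyloxy)benzaldehyde | CC(C)=CCOc1ccc(C=O)cc1 | intermediate
15 | dimethyl (1-diazo-2-oxopropyl)phosphonate | COP(=O)(OC)C(=[N+]=[N-])C(C)=O | starting material
16 | 1-(2-diazoethenyl)-4-(3-methylbut-2-enyloxy)benzene | CC(C)=CCOc1ccc(C=C=[N+]=[N-])cc1 | intermediate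
17 | 1-ethynyl-4-(3-methylbut-2-enyloxy)benzene | C#Cc1ccc(OCC=C(C)C)cc1 | intermediate
18 | 2-methoxy-4,4,5,5-tetramethyl-1,3,2-dioxaborolane | COB1OC(C)(C)C(C)(C)O1 | starting material
19 | diisobutyl{1-[4-(3-methylbut-2-enyloxy)phenyl]ethenyl}alane | C=C(c1ccc(OCC=C(C)C)cc1)[Al](CC(C)C)CC(C)C | intermediate
20 | 4,4,5,5-tetramethyl-2-{1-[4-(3-methylbut-2-enyloxy)phenyl]ethenyl}-1,3,2-dioxaborolane | C=C(B1OC(C)(C)C(C)(C)O1)c1ccc(OCC=C(C)C)cc1 | intermediate
21 | 3-(3-methylbut-2-enyl)-2-{1-[4-(3-methylbut-2-enyloxy)phenyl]ethenyloxy}-4,6-bis(triisopropylsilyloxy)benzaldehyde | O=Cc1c(OC(=C)c2ccc(OCC=C(C)C)cc2)c(CC=C(C)C)c(O[Si](C(C)C)(C(C)C)C(C)C)cc1O[Si](C(C)C)(C(C)C)C(C)C | intermediate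
22 | (2S)-8-(3-methylbut-2-enyl)-2-[4-(3-methylbut-2-enyloxy)phenyl]-5,7-bis(triisopropylsilyloxy)-2,3-dihydro-4H-chromen-4-one | CC(C)=CCOc1ccc([C@@H]2CC(=O)c3c(O[Si](C(C)C)(C(C)C)C(C)C)cc(O[Si](C(C)C)(C(C)C)C(C)C)c(CC=C(C)C)c3O2)cc1 | intermediate
23 | (2S)-5,7-dihydroxy-8-(3-methylbut-2-enyl)-2-[4-(3-methylbut-2-enyloxy)phenyl]-2,3-dihydro-4H-chromen-4-one | CC(C)=CCOc1ccc([C@@H]2CC(=O)c3c(O)cc(O)c(CC=C(C)C)c3O2)cc1 | target

**Step count**

Total step count: 10. Longest linear sequence: 7 steps (steps 1, 2, 3, 4, 8, 9, 10).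

**Steps most likely to fail**

Step 9 (Proposed new method). The acyl rhodium hydride may lose carbon monoxide, insert with the wrong regiochemistry or expel the β-aryloxide from the alkyl rhodium intermediate. The cationic metal may also act as a Lewis acid and trigger an ionic Prins-type closure of the enol ether on the aldehyde, and facial selectivity may be low next to the bulky 5-silyloxy group. The fallback uses known chemistry only, gives up the hydroacylation, sets out from 11 and 17 and returns to the route at 22. Deprotonation of 17 (n-BuLi, THF, –78 °C, 2.2 equiv of acetylide) and addition to 11 should give the propargylic alcohol 2-{1-hydroxy-3-[4-(3-methylbut-2-enyloxy)phenyl]prop-2-yn-1-yl}-6-(3-methylbut-2-enyl)-3,5-bis(triisopropylsilyloxy)phenol F1. MnO2 (CH2Cl2, rt) should oxidise it to the ynone 1-[2-hydroxy-3-(3-methylbut-2-enyl)-4,6-bis(triisopropylsilyloxy)phenyl]-3-[4-(3-methylbut-2-enyloxy)phenyl]prop-2-yn-1-one F2. Amine-catalysed 6-endo-dig oxa-Michael closure (Et2NH, EtOH, rt) should give the flavone 8-(3-methylbut-2-enyl)-2-[4-(3-methylbut-2-enyloxy)phenyl]-5,7-bis(triisopropylsilyloxy)-4H-chromen-4-one F3. Copper hydride-catalysed asymmetric conjugate reduction of this chromone (Cu(OAc)2, (S)-DTBM-SEGPHOS or its antipode, (EtO)2MeSiH, t-BuOH, PhMe) would then deliver hydride to C2 and give 22 after protonation of the silyl enol ether.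

Step 8. C–O bond formation may be slow at the di-ortho-substituted, aldehyde-chelated phenoxide, so that protodeboronation and oxidative homocoupling consume the alkenyl boronate. The fallback replaces the coupling by ester methylenation with the formyl group brought in afterwards; it sets out from 4 (with 5 and 14) and returns to the route at 21. Ortho-bromination of 4 (NBS, cat. i-Pr2NH, CH2Cl2, –78 °C) should give 2-bromo-3,5-bis(triisopropylsilyloxy)phenol F4. O-tert-prenylation with 5 (Pd(PPh3)4, THF, 0 °C) should give 2-bromo-1-(2-methylbut-3-en-2-yloxy)-3,5-bis(triisopropylsilyloxy)benzene F5, and Claisen shift to the only free ortho carbon (N,N-diethylaniline, 130 °C) should give 2-bromo-6-(3-methylbut-2-enyl)-3,5-bis(triisopropylsilyloxy)phenol F6. Pinnick oxidation of 14 (NaClO2, NaH2PO4, 2-methylbut-2-ene, t-BuOH/H2O) gives 4-(3-methylbut-2-enyloxy)benzoic acid F7, which is esterified with F6 (EDC·HCl, DMAP, CH2Cl2) to 2-bromo-6-(3-methylbut-2-enyl)-3,5-bis(triisopropylsilyloxy)phenyl 4-(3-methylbut-2-enyloxy)benzoate F8. Methylenation of the ester with Cp2Ti(μ-Cl)(μ-CH2)AlMe2 (pyridine, THF/PhMe, –40 °C to rt) should give 1-bromo-2-{1-[4-(3-methylbut-2-enyloxy)phenyl]ethenyloxy}-3-(3-methylbut-2-enyl)-4,6-bis(triisopropylsilyloxy)benzene F9. Bromine–lithium exchange (t-BuLi, Et2O, –78 °C, kept cold to avoid silyl migration) and a DMF quench would then give 21.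

Step 2. The π-allyl palladium may be attacked by the electron-rich arene carbon instead of oxygen, or the tertiary ether may equilibrate to the linear O-prenyl ether by reversible ionisation. The fallback builds the tertiary ether without a π-allyl intermediate; it sets out from 4 and returns to the route at 6. Copper-catalysed propargylic etherification of 4 with purchased 3-chloro-3-methylbut-1-yne (CuCl2·2H2O cat., DBU, MeCN, 0 °C) should give 1-(2-methylbut-3-yn-2-yloxy)-3,5-bis(triisopropylsilyloxy)benzene F10, and semi-hydrogenation (H2, Pd/CaCO3 poisoned with Pb(OAc)2, quinoline, EtOAc) would give 6.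

**Further compounds**

F1 | step 9 | 2-{1-hydroxy-3-[4-(3-methylbut-2-enyloxy)phenyl]prop-2-yn-1-yl}-6-(3-methylbut-2-enyl)-3,5-bis(triisopropylsilyloxy)phenol | OC(C#Cc1ccc(OCC=C(C)C)cc1)c1c(O)c(CC=C(C)C)c(O[Si](C(C)C)(C(C)C)C(C)C)cc1O[Si](C(C)C)(C(C)C)C(C)C
F2 | step 9 | 1-[2-hydroxy-3-(3-methylbut-2-enyl)-4,6-bis(triisopropylsilyloxy)phenyl]-3-[4-(3-methylbut-2-enyloxy)phenyl]prop-2-yn-1-one | O=C(C#Cc1ccc(OCC=C(C)C)cc1)c1c(O)c(CC=C(C)C)c(O[Si](C(C)C)(C(C)C)C(C)C)cc1O[Si](C(C)C)(C(C)C)C(C)C
F3 | step 9 | 8-(3-methylbut-2-enyl)-2-[4-(3-methylbut-2-enyloxy)phenyl]-5,7-bis(triisopropylsilyloxy)-4H-chromen-4-one | CC(C)=CCOc1ccc(-c2cc(=O)c3c(O[Si](C(C)C)(C(C)C)C(C)C)cc(O[Si](C(C)C)(C(C)C)C(C)C)c(CC=C(C)C)c3o2)cc1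
F4 | step 8 | 2-bromo-3,5-bis(triisopropylsilyloxy)phenol | Oc1cc(O[Si](C(C)C)(C(C)C)C(C)C)cc(O[Si](C(C)C)(C(C)C)C(C)C)c1Br
F5 | step 8 | 2-bromo-1-(2-methylbut-3-en-2-yloxy)-3,5-bis(triisopropylsilyloxy)benzene | C=CC(C)(C)Oc1cc(O[Si](C(C)C)(C(C)C)C(C)C)cc(O[Si](C(C)C)(C(C)C)C(C)C)c1Br
F6 | step 8 | 2-bromo-6-(3-methylbut-2-enyl)-3,5-bis(triisopropylsilyloxy)phenol | CC(C)=CCc1c(O)c(Br)c(O[Si](C(C)C)(C(C)C)C(C)C)cc1O[Si](C(C)C)(C(C)C)C(C)C
F7 | step 8 | 4-(3-methylbut-2-enyloxy)benzoic acid | CC(C)=CCOc1ccc(C(=O)O)cc1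
F8 | step 8 | 2-bromo-6-(3-methylbut-2-enyl)-3,5-bis(triisopropylsilyloxy)phenyl 4-(3-methylbut-2-enyloxy)benzoate | CC(C)=CCOc1ccc(C(=O)Oc2c(Br)c(O[Si](C(C)C)(C(C)C)C(C)C)cc(O[Si](C(C)C)(C(C)C)C(C)C)c2CC=C(C)C)cc1
F9 | step 8 | 1-bromo-2-{1-[4-(3-methylbut-2-enyloxy)phenyl]ethenyloxy}-3-(3-methylbut-2-enyl)-4,6-bis(triisopropylsilyloxy)benzene | C=C(Oc1c(Br)c(O[Si](C(C)C)(C(C)C)C(C)C)cc(O[Si](C(C)C)(C(C)C)C(C)C)c1CC=C(C)C)c1ccc(OCC=C(C)C)cc1
F10 | step 2 | 1-(2-methylbut-3-yn-2-yloxy)-3,5-bis(triisopropylsilyloxy)benzene | C#CC(C)(C)Oc1cc(O[Si](C(C)C)(C(C)C)C(C)C)cc(O[Si](C(C)C)(C(C)C)C(C)C)c1
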